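The runs stem from a simulated flask with made-up constants; the scatter is artificial.

I have to choose between ochre and teal, two recipes that differ in their charge of free catalyst, and I judge them by the excess of left-handed product over right-handed product in the product.

the same everywhere: left-handed substrate 20 mM; right-handed substrate 20 mM; gas 1.3 mM (held)

| run | free catalyst | remark | time |
|---|---|---|---|
| alder | 16 µM | run made earlier |  |
| ochre | 14 µM |  | 2.5 h |
| teal | 10 µM |  | 2.5 h |

- the winner by excess of left-handed product over right-handed product in the product; "neither" if no more than 2 percentage points parts them (ochre / teal / neither)
- excess of left-handed product over right-handed product in the product at the end, ochre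
- excess of left-handed product over right-handed product in the product at the end, teal

- free catalyst is single-handed; left-handed substrate and right-handed substrate are mirror images of each other, charged as a racemate, each of them at the stated concentration
- at the start none of the gas is in solution
- an excess is below zero if the other one leads
- no earlier run changes the charge of free catalyst; that part of a forecast is a guess

alder run (percent of the left-handed substrate and right-handed substrate together charged)

| time / h | left-handed product / % | right-handed product / % | left-handed substrate / % |
|---|---|---|---|
| 0.200 | 3.7 | 1.7 | 46.7 |
| 0.500 | 8.0 | 4.8 | 41.6 |
| 1.00 | 14.9 | 9.5 | 34.4 |
| 2.50 | 29.1 | 19.2 | 20.7 |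

(each reading ± 0.3 percentage points)

I read the alder table downward. The excess reads 37.0% in the first row, where a scatter of 0.3 percentage points sits on a right-handed product of 1.7%, and 20.5% in the last row, so in alder the excess is no constant. Left-handed substrate and left-handed product sum to 49.8% in the last row, so I take right-handed product as the measure of right-handed substrate gone.

The last row then gives s = 1.82, the selectivity factor: the logarithm of the fraction of left-handed substrate left over the logarithm of the fraction of right-handed substrate left. The second and third rows read 1.82 and 1.77, so in alder s holds while the excess moves.

If both substrates go by the same steps with the same orders, any concentration they share cancels in s. What is left of left-handed substrate then gives what is left of right-handed substrate, and the excess is the difference of those two fractions over the sum of what has gone. No earlier run changes the charge of free catalyst, so this step is a guess: if a smaller charge gives less conversion at 2.5 h, the excess stands higher, and I expect teal slightly ahead, its charge of 10 µM being smaller than the 14 µM of ochre.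

The forecast gives ochre 21.3% and teal 23.2%, hence neither, with a gap of 1.9 points against the margin of 2 points. It says itself: “The catalyst order is a guess.”

The flask gives neither: ochre 21.6%, and teal 22.3%, ahead by 0.70 points.

    2 free catalyst → spent catalyst (k = 9.60 /M/s)
    partner + free catalyst + left-handed substrate → free catalyst + left-handed product (k = 24000 /M²/s)
    gas ⇌ partner, rate k3*(csat - [partner]) (kL = 0.00340 /s)
    partner → decomposed reagent (k = 2.10 × 10⁻⁴ /s)
    partner + free catalyst + right-handed substrate → free catalyst + right-handed product (k = 13000 /M²/s)

Applied to the 43% of left-handed substrate left in ochre, s gives an excess of 21.1%. Applied to the 33% of left-handed substrate left in a second flask, the same as ochre but charged with 0.056 mM of free catalyst, it gives 19.0%, where that flask stands at 19.6%. At 2.50 h ochre holds 4.09 µM of free catalyst and teal 3.67 µM, a ratio smaller than that of their charges, with 70.8% of the ochre charge and 63.3% of the teal charge standing as spent catalyst.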